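## Retrosynthetic overview

1. Target 28 ⇐ keto diol 24 by bis-angeloylation, then C2=C3 dehydrogenation (C11 is a bridgehead, so only one enone can form).
2. 24 ⇐ tricyclic β-keto ester 19: ketoreductase reduction at C7, alkoxide-directed (Fráter–Seebach) methylation at C6, ester reduction, then oxidation and 1,3-anti reduction to invert C7.
3. Seven-membered ring (closed last) ⇐ Dieckmann condensation of bicyclic diester 18; its C5–H comes from hydroxyl-directed hydrogenation of an alkylidene ester made by HWE on cyclobutanone 14.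
4. Cyclobutane and six-membered ring (closed together, first) ⇐ intramolecular vinylketene–alkene [2+2] of dienoic acid 11, steered by the C1 silyloxy stereocentre.
5. 11 ⇐ catalytic asymmetric vinylogous Mukaiyama aldol of enal 6 (from geranyl acetate) with silyl dienolate 8 (from tert-butyl 3-methylbut-2-enoate).

Atom labels used below: C1 = ketone carbon of the target; C2=C3(C12H3); C4 and C11 = cyclobutane CH carbons flanking the enone; C5 = cyclobutane CH bonded to C6; C6 = quaternary carbon (C15H3, C14H2O); C7 = CH–O; C8, C9 = CH2; C10 = cyclobutane C(C13H3). "Upper face" = side of the C1–C3 bridge, "lower face" = side of the C6–C9 bridge.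

Assumption: geranyl acetate, tert-butyl 3-methylbut-2-enoate, tert-butyl 2-(diethoxyphosphoryl)acetate and angelic acid are bought as achiral materials; the ketoreductase is chosen from a commercial screening panel for the required (7R) sense, and the sense of the aldol catalyst in step 6 follows the published model and is checked by Mosher ester analysis.

## Route

Step 1
Reactants: 1 geranyl acetate
Product: 2 (2E)-3-methyl-6-oxohex-2-en-1-yl acetate
Conditions: O3 (1.0 equiv), pyridine (3 equiv), CH2Cl2, −78 °C
Reagents that add atoms: ozone [O-][O+]=O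
Why: Criegee ozonolysis cleaves only the distal trisubstituted alkene, which is far more electron-rich than the 2,3-alkene deactivated by the allylic acetate, and pyridine gives the aldehyde directly; no stereocentre is formed.

Step 2
Reactants: 2 (2E)-3-methyl-6-oxohex-2-en-1-yl acetate
Product: 4 methyl (4E)-6-acetoxy-4-methylhex-4-enoate, via acid 3 (not isolated)
Conditions: NaClO2, NaH2PO4, 2-methylbut-2-ene, tBuOH/H2O, 0 °C → rt; then crude acid, Me3SiCHN2, MeOH/toluene, 0 °C
Reagents that add atoms: sodium chlorite [Na+].[O-]Cl=O; (trimethylsilyl)diazomethane C[Si](C)(C)C=[N+]=[N-]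
Why: Pinnick oxidation of the saturated aldehyde (the scavenger protects the alkene) followed by O-methylation of the crude acid leaves the allylic acetate and the (E)-alkene untouched.

Step 3
Reactants: 4 methyl (4E)-6-acetoxy-4-methylhex-4-enoate
Product: 5 methyl (4E)-6-hydroxy-4-methylhex-4-enoate
Conditions: K2CO3 (0.2 equiv), MeOH, 0 °C → rt
Reagents that add atoms: none
Why: Base-catalysed transesterification removes the acetate while the methyl ester is invariant in methanol.

Step 4
Reactants: 5 methyl (4E)-6-hydroxy-4-methylhex-4-enoate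
Product: 6 methyl (4E)-4-methyl-6-oxohex-4-enoate
Conditions: activated MnO2 (15 equiv), CH2Cl2, rt
Reagents that add atoms: none
Why: Selective allylic alcohol oxidation gives the (E)-enal without touching the ester or the alkene geometry.

Step 5
Reactants: 7 tert-butyl 3-methylbut-2-enoate
Product: 8 tert-butyl[(1-tert-butoxy-3-methylbuta-1,3-dien-1-yl)oxy]dimethylsilane
Conditions: LiN(iPr)2 (1.1 equiv), THF, −78 °C; tBuMe2SiCl, DMPU, −78 °C → rt
Reagents that add atoms: tert-butyldimethylsilyl chloride CC(C)(C)[Si](C)(C)Cl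
Why: γ-Deprotonation of the senecioate and O-silylation of the extended enolate give the silyl dienol ether needed for the vinylogous aldol.

Step 6
Reactants: 6 methyl (4E)-4-methyl-6-oxohex-4-enoate; 8 tert-butyl[(1-tert-butoxy-3-methylbuta-1,3-dien-1-yl)oxy]dimethylsilane
Product: 9 1-tert-butyl 10-methyl (2E,5S,6E)-5-hydroxy-3,7-dimethyldeca-2,6-dienedioate
Conditions: SiCl4 (1.1 equiv), Denmark BINAM-derived bisphosphoramide (5 mol%, the enantiomer directing Si-face attack, (S,S) by the published model), iPr2NEt (10 mol%), CH2Cl2, −78 °C; aq. NaHCO3/KF work-up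
Reagents that add atoms: none
Why: In this Lewis-base-activated SiCl4 vinylogous Mukaiyama aldol the chiral phosphoramide-bound silyl cation activates the enal and the dienolate adds through its γ-carbon to the Si face, creating the first stereocentre (C1, S) by asymmetric catalysis with the (E)-enoate formed exclusively.

Step 7
Reactants: 9 1-tert-butyl 10-methyl (2E,5S,6E)-5-hydroxy-3,7-dimethyldeca-2,6-dienedioate
Product: 11 (2E,5S,6E)-5-[(tert-butyldimethylsilyl)oxy]-10-methoxy-3,7-dimethyl-10-oxodeca-2,6-dienoic acid, via TBS ester 10 (not isolated)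
Conditions: tBuMe2SiOTf (3 equiv), 2,6-lutidine (4 equiv), CH2Cl2, 0 °C → rt; then K2CO3 (0.1 equiv), MeOH/H2O, 0 °C, 30 min; pH 4 work-up
Reagents that add atoms: tert-butyldimethylsilyl trifluoromethanesulfonate CC(C)(C)[Si](C)(C)OS(=O)(=O)C(F)(F)F
Why: The silyl triflate silylates the carbinol and cleaves the tert-butyl ester (loss of isobutene) to a labile silyl ester, which brief mild methanolysis converts to the acid while the methyl ester and the silyl ether survive.

Step 8
Reactants: 11 (2E,5S,6E)-5-[(tert-butyldimethylsilyl)oxy]-10-methoxy-3,7-dimethyl-10-oxodeca-2,6-dienoic acid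
Product: 14 methyl 3-[(1R,4S,5R,7R)-4-[(tert-butyldimethylsilyl)oxy]-7-methyl-2-methylidene-6-oxobicyclo[3.1.1]heptan-7-yl]propanoate, via acid chloride 12 (not isolated), via vinylketene 13 (not isolated)
Conditions: 1-chloro-N,N,2-trimethylprop-1-en-1-amine, CH2Cl2, 0 °C → rt; then slow addition (6 h) to Et3N (5 equiv), toluene, 110 °C, final 0.005 M
Reagents that add atoms: none
Why: In this intramolecular vinylketene–alkene [2+2] cycloaddition (the bergamotene-type closure) the ketene carbonyl carbon bonds to the less substituted alkene carbon to give the bridged bicyclo[3.1.1]heptan-6-one, the (E)-alkene places the C10 methyl on the upper face, and the C1 silyloxy group takes the position remote from that methyl, so C4, C10 and C11 are set from C1 (the minor diastereomer is removed by chromatography).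

Step 9
Reactants: 14 methyl 3-[(1R,4S,5R,7R)-4-[(tert-butyldimethylsilyl)oxy]-7-methyl-2-methylidene-6-oxobicyclo[3.1.1]heptan-7-yl]propanoate; 15 tert-butyl 2-(diethoxyphosphoryl)acetate
Product: 16 tert-butyl 2-[4-[(tert-butyldimethylsilyl)oxy]-7-(3-methoxy-3-oxopropyl)-7-methyl-2-methylidenebicyclo[3.1.1]heptan-6-ylidene]acetate (ring configuration of 14; alkene isomer mixture)
Conditions: NaH (1.3 equiv), 15 (1.5 equiv), THF, 0 °C; then 14, 65 °C
Reagents that add atoms: none
Why: Horner–Wadsworth–Emmons olefination of the strained, non-enolisable cyclobutanone; the alkene geometry is irrelevant because C5 and C6 become sp3 in step 11.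

Step 10
Reactants: 16 tert-butyl 2-[4-[(tert-butyldimethylsilyl)oxy]-7-(3-methoxy-3-oxopropyl)-7-methyl-2-methylidenebicyclo[3.1.1]heptan-6-ylidene]acetate
Product: 17 tert-butyl 2-[4-hydroxy-7-(3-methoxy-3-oxopropyl)-7-methyl-2-methylidenebicyclo[3.1.1]heptan-6-ylidene]acetate (ring configuration of 14)
Conditions: Bu4NF (1.2 equiv), THF, 0 °C → rt; aq. NH4Cl
Reagents that add atoms: none
Why: Fluoride cleaves the secondary silyl ether and unmasks the C1 hydroxyl that directs the next step.

Step 11
Reactants: 17 tert-butyl 2-[4-hydroxy-7-(3-methoxy-3-oxopropyl)-7-methyl-2-methylidenebicyclo[3.1.1]heptan-6-ylidene]acetate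
Product: 18 methyl 3-[6-(2-tert-butoxy-2-oxoethyl)-4-hydroxy-2,7-dimethylbicyclo[3.1.1]heptan-7-yl]propanoate (C5–H on the upper face so both ester arms are cis on the cyclobutane; C3 methyl toward C10)
Conditions: [Ir(cod)(PCy3)(py)]PF6 (10 mol%), H2 (1–4 atm), CH2Cl2, rt
Reagents that add atoms: none
Why: In this hydroxyl-directed hydrogenation the iridium bound to the C1 hydroxyl delivers H2 to the upper face of the C5=C6 alkene, so the acetate arm ends up on the lower face next to the propanoate arm (sets C5), and the methylidene is saturated from the same side (transient C3 centre).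

Step 12
Reactants: 18 methyl 3-[6-(2-tert-butoxy-2-oxoethyl)-4-hydroxy-2,7-dimethylbicyclo[3.1.1]heptan-7-yl]propanoate
Product: 19 tert-butyl 1-hydroxy-7-oxo-15-norlongipinan-14-oate (tricyclic β-keto ester; C1–OH toward C5; C6 epimers and enol)
Conditions: KOtBu (3.5 equiv), THF, 0 °C → rt, 0.02 M; AcOH quench
Reagents that add atoms: none
Why: In this Dieckmann condensation the tert-butyl ester enolate attacks the methyl ester (the hindered tert-butyl ester is not attacked, which fixes the regiochemistry), the seven-membered ring closes because both arms are held cis on the cyclobutane, and the product is driven forward as its enolate.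

Step 13
Reactants: 19 tert-butyl 1-hydroxy-7-oxo-15-norlongipinan-14-oate
Product: 20 tert-butyl (6S,7R)-1,7-dihydroxy-15-norlongipinan-14-oate (cis hydroxy ester)
Conditions: ketoreductase (NADPH-dependent, (R)-selective for 2-oxocycloalkanecarboxylates), NADP+ (cat.), propan-2-ol (10% v/v), potassium phosphate buffer pH 7.0, DMSO (5% v/v), 30 °C
Reagents that add atoms: none
Why: In this enzymatic carbonyl reduction with dynamic kinetic resolution the ketoreductase transfers hydride from NADPH to one face of the C7 ketone while C6 equilibrates through the enol, so C7 (R) is set by the enzyme independently of the remote, nearly mirror-symmetric skeleton.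

Step 14
Reactants: 20 tert-butyl (6S,7R)-1,7-dihydroxy-15-norlongipinan-14-oate
Product: 21 tert-butyl (6S,7R)-1,7-dihydroxylongipinan-14-oate
Conditions: LiN(iPr)2 (3.5 equiv), THF, −78 → −20 °C; MeI (1.5 equiv), DMPU, −78 → −10 °C
Reagents that add atoms: iodomethane CI
Why: In this Fráter–Seebach alkylation the chelated lithium alkoxide–enolate is methylated anti to the C7 alkoxide, so the quaternary C6 carries CH3 on the C11 side and the ester on the C4 side, as in the target.

Step 15
Reactants: 21 tert-butyl (6S,7R)-1,7-dihydroxylongipinan-14-oate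
Product: 22 (6R,7R)-longipinane-1,7,14-triol
Conditions: LiAlH4 (4 equiv), THF, 0 → 65 °C; H2O/aq. NaOH work-up
Reagents that add atoms: none
Why: Hydride reduction of the hindered ester gives the primary C14 alcohol.

Step 16
Reactants: 22 (6R,7R)-longipinane-1,7,14-triol
Product: 23 (6R)-14-hydroxylongipinane-1,7-dione
Conditions: aq. NaOCl (2.4 equiv), AcOH, 15–25 °C
Reagents that add atoms: none
Why: Stevens oxidation (hypochlorite in acetic acid) oxidises secondary alcohols much faster than primary ones, so C1 and C7 become ketones while the neopentyl C14 alcohol survives; this erases the relay centre at C7.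

Step 17
Reactants: 23 (6R)-14-hydroxylongipinane-1,7-dione
Product: 24 (6R,7S)-7,14-dihydroxylongipinan-1-one
Conditions: Me4NBH(OAc)3 (5 equiv), MeCN/AcOH (1:1), −30 °C
Reagents that add atoms: none
Why: In this Evans–Saksena hydroxyl-directed reduction the acetoxyborohydride bound to the C14 oxygen delivers hydride to the C7 ketone from the face of the CH2OH arm, giving the 1,3-anti diol (C7 S, OH cis to the C6 methyl), while the undirected C1 ketone is not reduced.

Step 18
Reactants: 24 (6R,7S)-7,14-dihydroxylongipinan-1-one; 25 angelic acid [(2Z)-2-methylbut-2-enoic acid]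
Product: 27 (6R,7S)-1-oxolongipinane-7,14-diyl bis[(2Z)-2-methylbut-2-enoate], via mixed anhydride 26 (not isolated)
Conditions: 25 (6 equiv), 2,4,6-trichlorobenzoyl chloride (6 equiv), Et3N, toluene, rt, 2 h; then 24, toluene, 80 °C
Reagents that add atoms: none
Why: Yamaguchi-type esterification through the mixed trichlorobenzoic anhydride, run without a nucleophilic catalyst, acylates both the primary and the hindered secondary alcohol while keeping the (Z)-geometry of the angelate.

Step 19
Reactants: 27 (6R,7S)-1-oxolongipinane-7,14-diyl bis[(2Z)-2-methylbut-2-enoate]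
Product: 28 (4R,5S,6R,7S,10R,11R)-1-oxolongipin-2-ene-7,14-diyl bis[(2Z)-2-methylbut-2-enoate] (CNP0240716.1)
Conditions: IBX (3 equiv), 4-methoxypyridine N-oxide (3 equiv), DMSO, 25 → 45 °C
Reagents that add atoms: none
Why: IBX-mediated α,β-dehydrogenation of the ketone can enolise only toward C2 (C11 is a bridgehead), so the C2=C3 bond of the enone forms regiospecifically and the transient C3 centre disappears.

## Compound list

1 | geranyl acetate [(2E)-3,7-dimethylocta-2,6-dien-1-yl acetate] | CC(C)=CCC/C(C)=C/COC(C)=O | starting material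
2 | (2E)-3-methyl-6-oxohex-2-en-1-yl acetate | O=CCC/C(C)=C/COC(C)=O | intermediate
3 | (4E)-6-acetoxy-4-methylhex-4-enoic acid | OC(=O)CC/C(C)=C/COC(C)=O | intermediate
4 | methyl (4E)-6-acetoxy-4-methylhex-4-enoate | COC(=O)CC/C(C)=C/COC(C)=O | intermediate
5 | methyl (4E)-6-hydroxy-4-methylhex-4-enoate | COC(=O)CC/C(C)=C/CO | intermediate
6 | methyl (4E)-4-methyl-6-oxohex-4-enoate | COC(=O)CC/C(C)=C/C=O | intermediate
7 | tert-butyl 3-methylbut-2-enoate | CC(C)=CC(=O)OC(C)(C)C | starting material
8 | tert-butyl[(1-tert-butoxy-3-methylbuta-1,3-dien-1-yl)oxy]dimethylsilane | C=C(C)C=C(OC(C)(C)C)O[Si](C)(C)C(C)(C)C | intermediate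
9 | 1-tert-butyl 10-methyl (2E,5S,6E)-5-hydroxy-3,7-dimethyldeca-2,6-dienedioate | CC(C)(C)OC(=O)/C=C(\C)C[C@H](O)/C=C(\C)CCC(=O)OC | intermediate
10 | tert-butyldimethylsilyl ester of acid 11 (silyl ether and silyl ester) | CC(C)(C)[Si](C)(C)OC(=O)/C=C(\C)C[C@H](O[Si](C)(C)C(C)(C)C)/C=C(\C)CCC(=O)OC | intermediate
11 | (2E,5S,6E)-5-[(tert-butyldimethylsilyl)oxy]-10-methoxy-3,7-dimethyl-10-oxodeca-2,6-dienoic acid | OC(=O)/C=C(\C)C[C@H](O[Si](C)(C)C(C)(C)C)/C=C(\C)CCC(=O)OC | intermediate
12 | acid chloride of 11 | ClC(=O)/C=C(\C)C[C@H](O[Si](C)(C)C(C)(C)C)/C=C(\C)CCC(=O)OC | intermediate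
13 | vinylketene, methyl (4E,6S)-6-[(tert-butyldimethylsilyl)oxy]-4-methyl-8-methylidene-10-oxodeca-4,9-dienoate | O=C=CC(=C)C[C@H](O[Si](C)(C)C(C)(C)C)/C=C(\C)CCC(=O)OC | intermediate
14 | methyl 3-[(1R,4S,5R,7R)-4-[(tert-butyldimethylsilyl)oxy]-7-methyl-2-methylidene-6-oxobicyclo[3.1.1]heptan-7-yl]propanoate (silyloxy on the side of the carbonyl bridge; 7-methyl toward the three-carbon bridge) | COC(=O)CC[C@]1(C)[C@H]2C(=C)C[C@H](O[Si](C)(C)C(C)(C)C)[C@@H]1C2=O | intermediate
15 | tert-butyl 2-(diethoxyphosphoryl)acetate | CCOP(=O)(OCC)CC(=O)OC(C)(C)C | starting material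
16 | tert-butyl 2-[4-[(tert-butyldimethylsilyl)oxy]-7-(3-methoxy-3-oxopropyl)-7-methyl-2-methylidenebicyclo[3.1.1]heptan-6-ylidene]acetate (ring configuration of 14; alkene isomers) | COC(=O)CC[C@]1(C)[C@H]2C(=C)C[C@H](O[Si](C)(C)C(C)(C)C)[C@@H]1C2=CC(=O)OC(C)(C)C | intermediate
17 | tert-butyl 2-[4-hydroxy-7-(3-methoxy-3-oxopropyl)-7-methyl-2-methylidenebicyclo[3.1.1]heptan-6-ylidene]acetate (ring configuration of 14) | COC(=O)CC[C@]1(C)[C@H]2C(=C)C[C@H](O)[C@@H]1C2=CC(=O)OC(C)(C)C | intermediate
18 | methyl 3-[6-(2-tert-butoxy-2-oxoethyl)-4-hydroxy-2,7-dimethylbicyclo[3.1.1]heptan-7-yl]propanoate (C5–H upper face; ester arms cis; C3 methyl toward C10) | COC(=O)CC[C@]1(C)[C@H]2[C@@H](C)C[C@H](O)[C@@H]1[C@H]2CC(=O)OC(C)(C)C | intermediate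
19 | tert-butyl 1-hydroxy-7-oxo-15-norlongipinan-14-oate (C6 epimers and enol) | O=C1CC[C@]2(C)[C@H]3[C@@H](C)C[C@H](O)[C@@H]2[C@H]3C1C(=O)OC(C)(C)C | intermediate
20 | tert-butyl (6S,7R)-1,7-dihydroxy-15-norlongipinan-14-oate | O[C@@H]1CC[C@]2(C)[C@H]3[C@@H](C)C[C@H](O)[C@@H]2[C@H]3[C@@H]1C(=O)OC(C)(C)C | intermediate
21 | tert-butyl (6S,7R)-1,7-dihydroxylongipinan-14-oate | O[C@@H]1CC[C@]2(C)[C@H]3[C@@H](C)C[C@H](O)[C@@H]2[C@H]3[C@]1(C)C(=O)OC(C)(C)C | intermediate
22 | (6R,7R)-longipinane-1,7,14-triol | O[C@@H]1CC[C@]2(C)[C@H]3[C@@H](C)C[C@H](O)[C@@H]2[C@H]3[C@]1(C)CO | intermediate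
23 | (6R)-14-hydroxylongipinane-1,7-dione | O=C1CC[C@]2(C)[C@H]3[C@@H](C)CC(=O)[C@@H]2[C@H]3[C@]1(C)CO | intermediate
24 | (6R,7S)-7,14-dihydroxylongipinan-1-one | O[C@H]1CC[C@]2(C)[C@H]3[C@@H](C)CC(=O)[C@@H]2[C@H]3[C@]1(C)CO | intermediate
25 | angelic acid [(2Z)-2-methylbut-2-enoic acid] | C/C=C(/C)C(=O)O | starting material
26 | angelic 2,4,6-trichlorobenzoic anhydride | C/C=C(/C)C(=O)OC(=O)c1c(Cl)cc(Cl)cc1Cl | intermediate
27 | (6R,7S)-1-oxolongipinane-7,14-diyl bis[(2Z)-2-methylbut-2-enoate] | C/C=C(/C)C(=O)O[C@H]1CC[C@]2(C)[C@H]3[C@@H](C)CC(=O)[C@@H]2[C@H]3[C@]1(C)COC(=O)/C(C)=C\C | intermediate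
28 | (4R,5S,6R,7S,10R,11R)-1-oxolongipin-2-ene-7,14-diyl bis[(2Z)-2-methylbut-2-enoate] (CNP0240716.1) | C/C=C(/C)C(=O)OC[C@@]1(C)[C@@H]2[C@H]3C(=O)C=C(C)[C@@H]2[C@@]3(C)CC[C@@H]1OC(=O)/C(C)=C\C | target

## Summary

Total step count: 19. Longest linear sequence: 18 steps (steps 1–4 and 6–19; step 5 is a one-step side branch).

Three steps most likely to fail:

Step 8 (vinylketene [2+2]). Risks are ketene oligomerisation, reduced nucleophilicity of the alkene next to the silyloxy group and incomplete facial control. Fallback: use the more electrophilic, non-dimerising keteniminium ion instead of the ketene. Setting out from acid 11, amide coupling with pyrrolidine followed by deconjugation (LiN(iPr)2, then kinetic protonation) gives the 3-methylidene pyrrolidine amide F1. Tf2O and 2,4,6-collidine in 1,2-dichloroethane at 80 °C generate the vinylketeniminium salt, which cyclises in the same regio- and stereochemical sense to the cyclobutaniminium triflate F2. Hydrolysis with aqueous NaHCO3 comes back to the route at ketone 14.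

Step 11 (hydroxyl-directed hydrogenation). The catalyst must reach the concave upper face of C5, and it may reduce only the unhindered methylidene or add from below. Fallback: replace metal-hydride delivery by electron transfer with internal proton delivery. Setting out from 17, SmI2 in THF/HMPA without an external proton donor reduces only the conjugated ester, and the samarium-bound C1 hydroxyl protonates C5 from above to give the methylidene-retaining hydroxy diester F3. Hydrogenation over Pd/C then saturates the methylidene from its open face and comes back to the route at 18.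

Step 13 (ketoreductase reduction). The bulky tricyclic keto ester may not be accepted, or the wrong face may be reduced. Fallback: set C6 by auxiliary control instead of by the enzyme relay. Setting out from 19, condensation with the appropriate enantiomer of tert-butyl valinate gives the chiral enamino ester F4. Lithiation (LiN(iPr)2) and methylation, with the solvent/additive also chosen for the 6S sense, then mild acid hydrolysis give the quaternary keto ester F5. LiAlH4 reduces it to the triol F6 as a mixture of C7 epimers, and the oxidation of step 16 converges both epimers, so the route is rejoined at 23.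

Further compounds
F1 | step 8 | methyl (4E,6S)-6-[(tert-butyldimethylsilyl)oxy]-4-methyl-8-methylidene-10-oxo-10-(pyrrolidin-1-yl)dec-4-enoate | O=C(N1CCCC1)CC(=C)C[C@H](O[Si](C)(C)C(C)(C)C)/C=C(\C)CCC(=O)OC
F2 | step 8 | 1-[4-[(tert-butyldimethylsilyl)oxy]-7-(3-methoxy-3-oxopropyl)-7-methyl-2-methylidenebicyclo[3.1.1]heptan-6-ylidene]pyrrolidinium trifluoromethanesulfonate (ring configuration of 14) | COC(=O)CC[C@]1(C)[C@H]2C(=C)C[C@H](O[Si](C)(C)C(C)(C)C)[C@@H]1C2=[N+]1CCCC1.[O-]S(=O)(=O)C(F)(F)F
F3 | step 11 | methyl 3-[6-(2-tert-butoxy-2-oxoethyl)-4-hydroxy-7-methyl-2-methylidenebicyclo[3.1.1]heptan-7-yl]propanoate (C5–H upper face; ester arms cis) | COC(=O)CC[C@]1(C)[C@H]2C(=C)C[C@H](O)[C@@H]1[C@H]2CC(=O)OC(C)(C)C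
F4 | step 13 | tert-butyl 7-[(1-tert-butoxy-3-methyl-1-oxobutan-2-yl)amino]-1-hydroxy-15-norlongipin-6-en-14-oate (the valinate unit, a single enantiomer, is drawn without its stereodescriptor) | C1(NC(C(C)C)C(=O)OC(C)(C)C)CC[C@]2(C)[C@H]3[C@@H](C)C[C@H](O)[C@@H]2[C@H]3C=1C(=O)OC(C)(C)C
F5 | step 13 | tert-butyl (6S)-1-hydroxy-7-oxolongipinan-14-oate | O=C1CC[C@]2(C)[C@H]3[C@@H](C)C[C@H](O)[C@@H]2[C@H]3[C@]1(C)C(=O)OC(C)(C)C
F6 | step 13 | (6R)-longipinane-1,7,14-triol (C7 epimers) | OC1CC[C@]2(C)[C@H]3[C@@H](C)C[C@H](O)[C@@H]2[C@H]3[C@]1(C)CO
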